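The oxolane (O1, C2–C5; C3 carries the (S)-carbinol) is disconnected at C2–C3 and O1–C5. This reveals formaldehyde (O1, C2) and a C3–C4–C5 unit in which C3 is alpha and C5 gamma to the benzylic carbinol carbon on C3: the pattern of an aryl cyclopropyl ketone. In the key step MgI2 opens the cyclopropane at its CH2 with iodide, the magnesium enolate adds to formaldehyde (C2–C3) and the resulting alkoxide displaces iodide (O1–C5). The precursor is an enantioenriched trans-cyclopropyl aryl ketone that already carries the silyl-protected (R)-carbinol at the future C4; the (S)-carbinol follows by Felkin–Anh reduction of the ketone.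

Key step: step 5

Assumption: 9-O-methylquinine is taken to deliver the (1S,2S) cyclopropane in step 1; its pseudo-enantiomer 9-O-methylquinidine would be used instead if the first batch proved antipodal.

Step 1
Reactants: 1 2-bromo-1-[4-(benzyloxy)-3-methoxyphenyl]ethan-1-one; 2 N-methoxy-N-methylprop-2-enamide
Product: 3 (1S,2S)-2-[4-(benzyloxy)-3-methoxybenzoyl]-N-methoxy-N-methylcyclopropane-1-carboxamide
Conditions: 9-O-methylquinine (20 mol%), Cs2CO3 (1.3 equiv), MeCN, 80 °C, slow addition of 1
Reagents that add atoms: none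
Why: Cinchona-alkaloid-catalysed ammonium ylide cyclopropanation (Michael-initiated ring closure), in which the catalyst-bound ylide of 1 adds to the acrylamide and closes 3-exo-tet with release of the amine; the trans ring is the preferred outcome and the chiral ammonium group sets both ring stereocentres.

Step 2
Reactants: 3 (1S,2S)-2-[4-(benzyloxy)-3-methoxybenzoyl]-N-methoxy-N-methylcyclopropane-1-carboxamide
Product: 4 (1S,2S)-2-{(R)-[4-(benzyloxy)-3-methoxyphenyl](hydroxy)methyl}-N-methoxy-N-methylcyclopropane-1-carboxamide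
Conditions: trans-RuCl2[(S)-xylbinap][(S)-daipen] (0.5 mol%), KOtBu (2 mol%), H2 (8 atm), i-PrOH, 25 °C
Reagents that add atoms: none
Why: Noyori asymmetric hydrogenation of an aryl ketone, in which the catalyst distinguishes aryl from cyclopropyl and should set the (R)-carbinol under catalyst control while benzyl ethers, the N–O bond and the cyclopropane are left alone.

Step 3
Reactants: 4 (1S,2S)-2-{(R)-[4-(benzyloxy)-3-methoxyphenyl](hydroxy)methyl}-N-methoxy-N-methylcyclopropane-1-carboxamide
Product: 5 (1S,2S)-2-{(R)-[4-(benzyloxy)-3-methoxyphenyl][(tert-butyldimethylsilyl)oxy]methyl}-N-methoxy-N-methylcyclopropane-1-carboxamide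
Conditions: TBSCl, imidazole, DMF, 23 °C
Reagents that add atoms: tert-butyldimethylsilyl chloride, CC(C)(C)[Si](C)(C)Cl
Why: Standard silylation of a secondary alcohol under non-acidic conditions, which should spare the acid-sensitive cyclopropylcarbinyl benzylic position and leave all stereocentres untouched.

Step 4
Reactants: 5 (1S,2S)-2-{(R)-[4-(benzyloxy)-3-methoxyphenyl][(tert-butyldimethylsilyl)oxy]methyl}-N-methoxy-N-methylcyclopropane-1-carboxamide; 6 1-(benzyloxy)-4-bromo-2-methoxybenzene
Product: 9 [4-(benzyloxy)-3-methoxyphenyl][(1S,2S)-2-{(R)-[4-(benzyloxy)-3-methoxyphenyl][(tert-butyldimethylsilyl)oxy]methyl}cyclopropyl]methanone, via aryllithium 7 (not isolated), via lithium aminal alkoxide 8 (not isolated)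
Conditions: 6, n-BuLi, THF, −78 °C; then 5, −78 to −20 °C; then H2O
Reagents that add atoms: none
Why: Bromine–lithium exchange followed by Weinreb ketone synthesis, in which the chelated tetrahedral adduct 8 resists a second addition and collapses to the ketone only on work-up, with no stereocentre involved.

Step 5
Reactants: 9 [4-(benzyloxy)-3-methoxyphenyl][(1S,2S)-2-{(R)-[4-(benzyloxy)-3-methoxyphenyl][(tert-butyldimethylsilyl)oxy]methyl}cyclopropyl]methanone
Product: 12 [4-(benzyloxy)-3-methoxyphenyl][(3R,4R)-4-{(R)-[4-(benzyloxy)-3-methoxyphenyl][(tert-butyldimethylsilyl)oxy]methyl}oxolan-3-yl]methanone, via iodo magnesium enolate 10 (not isolated), via iodo aldolate 11 (not isolated)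
Conditions: MgI2 (1.0 equiv), CH2O (3 equiv, THF solution), THF, 65 °C, sealed tube
Reagents that add atoms: formaldehyde, C=O
Why: MgI2 activates the aryl ketone and iodide opens the cyclopropane by SN2 attack at its unsubstituted CH2 (homo-conjugate addition) to give the γ-iodo magnesium enolate 10, which adds to formaldehyde (aldol, C2–C3) to give alkoxide 11, and this displaces the primary iodide (O1–C5) and returns MgI2. The closest known reaction types are the MgI2-mediated ring expansion (formal [3+2]) of carbonyl-activated cyclopropanes with imines or aldehydes and the iodo-aldol reaction of aryl cyclopropyl ketones. The oxolane ring closes by 5-exo-tet O-alkylation, the C–C bond being made intermolecularly. The C4 stereocentre is carried over unchanged from the cyclopropane; the new C3 centre should be set trans to it by attack of formaldehyde on the enolate face anti to the large silyloxybenzyl group in the allylic-strain-minimised conformer, backed by equilibration of this epimerisable α-keto centre. The step needs iodide attack at CH2 rather than at the substituted ring carbon (secured by sterics and by the single ketone acceptor, which dictates the bond that breaks), mono-hydroxymethylation (limited CH2O, weakly basic medium) and survival of the benzylic silyl ether (mild, THF-solvated MgI2).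

Step 6
Reactants: 12 [4-(benzyloxy)-3-methoxyphenyl][(3R,4R)-4-{(R)-[4-(benzyloxy)-3-methoxyphenyl][(tert-butyldimethylsilyl)oxy]methyl}oxolan-3-yl]methanone
Product: 13 (S)-[4-(benzyloxy)-3-methoxyphenyl][(3R,4R)-4-{(R)-[4-(benzyloxy)-3-methoxyphenyl][(tert-butyldimethylsilyl)oxy]methyl}oxolan-3-yl]methanol
Conditions: LiBH(s-Bu)3, THF, −78 °C; then H2O
Reagents that add atoms: none
Why: Felkin–Anh-controlled hydride reduction of an α-branched aryl ketone, in which the bulky hydride should attack anti to the more substituted ring carbon C4 (large) with ring CH2 C2 as the medium group, giving the (S)-carbinol.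

Step 7
Reactants: 13 (S)-[4-(benzyloxy)-3-methoxyphenyl][(3R,4R)-4-{(R)-[4-(benzyloxy)-3-methoxyphenyl][(tert-butyldimethylsilyl)oxy]methyl}oxolan-3-yl]methanol
Product: 14 (S)-[4-(benzyloxy)-3-methoxyphenyl][(3R,4R)-4-{(R)-[4-(benzyloxy)-3-methoxyphenyl](hydroxy)methyl}oxolan-3-yl]methanol
Conditions: Bu4NF, THF, 23 °C; then H2O
Reagents that add atoms: none
Why: Fluoride-induced desilylation cleaves only the Si–O bond, so the benzylic configuration should be retained and the benzyl ethers untouched.

Step 8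
Reactants: 14 (S)-[4-(benzyloxy)-3-methoxyphenyl][(3R,4R)-4-{(R)-[4-(benzyloxy)-3-methoxyphenyl](hydroxy)methyl}oxolan-3-yl]methanol
Product: 15 4-[(S)-hydroxy{(3R,4R)-4-[(R)-hydroxy(4-hydroxy-3-methoxyphenyl)methyl]oxolan-3-yl}methyl]-2-methoxyphenol
Conditions: H2 (1 atm), 10% Pd/C, EtOAc–EtOH, 23 °C, stopped at full debenzylation
Reagents that add atoms: none
Why: Hydrogenolysis of aryl benzyl ethers is much faster than that of secondary benzylic alcohols under neutral conditions, so both phenols should be freed with the two carbinols intact.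

Compound list
1 | 2-bromo-1-[4-(benzyloxy)-3-methoxyphenyl]ethan-1-one | COc1cc(C(=O)CBr)ccc1OCc1ccccc1 | starting material
2 | N-methoxy-N-methylprop-2-enamide | C=CC(=O)N(C)OC | starting material
3 | (1S,2S)-2-[4-(benzyloxy)-3-methoxybenzoyl]-N-methoxy-N-methylcyclopropane-1-carboxamide | COc1cc(C(=O)[C@H]2C[C@@H]2C(=O)N(C)OC)ccc1OCc1ccccc1 | intermediate
4 | (1S,2S)-2-{(R)-[4-(benzyloxy)-3-methoxyphenyl](hydroxy)methyl}-N-methoxy-N-methylcyclopropane-1-carboxamide | COc1cc([C@H](O)[C@H]2C[C@@H]2C(=O)N(C)OC)ccc1OCc1ccccc1 | intermediate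
5 | (1S,2S)-2-{(R)-[4-(benzyloxy)-3-methoxyphenyl][(tert-butyldimethylsilyl)oxy]methyl}-N-methoxy-N-methylcyclopropane-1-carboxamide | COc1cc([C@H](O[Si](C)(C)C(C)(C)C)[C@H]2C[C@@H]2C(=O)N(C)OC)ccc1OCc1ccccc1 | intermediate
6 | 1-(benzyloxy)-4-bromo-2-methoxybenzene | COc1cc(Br)ccc1OCc1ccccc1 | starting material
7 | [4-(benzyloxy)-3-methoxyphenyl]lithium | COc1cc([Li])ccc1OCc1ccccc1 | intermediate (not isolated)
8 | lithium alkoxide of the tetrahedral adduct of 7 to the Weinreb amide of 5 (aminal carbon configuration not controlled) | COc1cc(C(O[Li])(N(C)OC)[C@H]2C[C@@H]2[C@@H](O[Si](C)(C)C(C)(C)C)c2ccc(OCc3ccccc3)c(OC)c2)ccc1OCc1ccccc1 | intermediate (not isolated)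
9 | [4-(benzyloxy)-3-methoxyphenyl][(1S,2S)-2-{(R)-[4-(benzyloxy)-3-methoxyphenyl][(tert-butyldimethylsilyl)oxy]methyl}cyclopropyl]methanone | COc1cc(C(=O)[C@H]2C[C@@H]2[C@@H](O[Si](C)(C)C(C)(C)C)c2ccc(OCc3ccccc3)c(OC)c2)ccc1OCc1ccccc1 | intermediate
10 | iodomagnesium (1Z,3S,4R)-1,4-bis[4-(benzyloxy)-3-methoxyphenyl]-4-[(tert-butyldimethylsilyl)oxy]-3-(iodomethyl)but-1-en-1-olate | COc1cc(/C(O[Mg]I)=C/[C@H](CI)[C@@H](O[Si](C)(C)C(C)(C)C)c2ccc(OCc3ccccc3)c(OC)c2)ccc1OCc1ccccc1 | intermediate (not isolated)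
11 | iodomagnesium alkoxide of (2R,3S,4R)-1,4-bis[4-(benzyloxy)-3-methoxyphenyl]-4-[(tert-butyldimethylsilyl)oxy]-2-(hydroxymethyl)-3-(iodomethyl)butan-1-one | COc1cc(C(=O)[C@@H](CO[Mg]I)[C@H](CI)[C@@H](O[Si](C)(C)C(C)(C)C)c2ccc(OCc3ccccc3)c(OC)c2)ccc1OCc1ccccc1 | intermediate (not isolated)
12 | [4-(benzyloxy)-3-methoxyphenyl][(3R,4R)-4-{(R)-[4-(benzyloxy)-3-methoxyphenyl][(tert-butyldimethylsilyl)oxy]methyl}oxolan-3-yl]methanone | COc1cc(C(=O)[C@H]2COC[C@@H]2[C@@H](O[Si](C)(C)C(C)(C)C)c2ccc(OCc3ccccc3)c(OC)c2)ccc1OCc1ccccc1 | intermediate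
13 | (S)-[4-(benzyloxy)-3-methoxyphenyl][(3R,4R)-4-{(R)-[4-(benzyloxy)-3-methoxyphenyl][(tert-butyldimethylsilyl)oxy]methyl}oxolan-3-yl]methanol | COc1cc([C@@H](O)[C@H]2COC[C@@H]2[C@@H](O[Si](C)(C)C(C)(C)C)c2ccc(OCc3ccccc3)c(OC)c2)ccc1OCc1ccccc1 | intermediate
14 | (S)-[4-(benzyloxy)-3-methoxyphenyl][(3R,4R)-4-{(R)-[4-(benzyloxy)-3-methoxyphenyl](hydroxy)methyl}oxolan-3-yl]methanol | COc1cc([C@@H](O)[C@H]2COC[C@@H]2[C@@H](O)c2ccc(OCc3ccccc3)c(OC)c2)ccc1OCc1ccccc1 | intermediate
15 | 4-[(S)-hydroxy{(3R,4R)-4-[(R)-hydroxy(4-hydroxy-3-methoxyphenyl)methyl]oxolan-3-yl}methyl]-2-methoxyphenol | COc1cc([C@@H](O)[C@H]2COC[C@@H]2[C@@H](O)c2ccc(O)c(OC)c2)ccc1O | target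

Total step count: 8. Longest linear sequence: 8 steps (1 to 15); aryl bromide 6 enters at step 4.

Steps most likely to fail

Step 5 (key step). The risk is ionisation of the benzylic silyl ether next to the cyclopropane (cyclopropylcarbinyl to homoallyl iodide rearrangement) under the Lewis acid, together with slow closure of the iodo aldolate or a second hydroxymethylation. The fallback sets out from 3 and returns at 14; it runs the ring expansion before the ionisable benzylic ether exists and sets both carbinols afterwards by Felkin–Anh additions. Keto amide 3 with MgI2 and CH2O in THF should give (3R,4R)-4-[4-(benzyloxy)-3-methoxybenzoyl]-N-methoxy-N-methyloxolane-3-carboxamide F1, the ketone enolate being the only one formed. LiBH(s-Bu)3 at −78 °C should reduce the ketone to the (S)-alcohol F2, and TBSCl with imidazole gives its silyl ether F3. i-Bu2AlH in THF at −78 °C reduces the Weinreb amide to the aldehyde F4. Aryllithium 7 (from 6) adds to F4 anti to the substituted ring carbon to give the syn (R)-carbinol, the mono-silyl ether F5, and Bu4NF then gives 14.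

Step 1. The risk is slow conjugate addition of the ammonium ylide to the weakly electrophilic acrylamide, self-condensation of the bromo ketone, or insufficient or opposite facial selectivity. The fallback sets out from 6 (as aryllithium 7) with purchased (−)-dimenthyl succinate and returns at 3; it takes the ring configuration from the menthyl auxiliary, whose sense is established. The succinate dianion (lithium 2,2,6,6-tetramethylpiperidide, THF, −78 °C) is alkylated twice by BrCH2Cl to give dimenthyl (1S,2S)-cyclopropane-1,2-dicarboxylate F6. AlMe3 with MeNH(OMe)·HCl in toluene converts it to the bis-Weinreb amide F7. One equivalent of 7 at −78 °C should give 3 by mono-addition, with recovered F7 recycled.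

Step 6. The risk is poor facial selectivity of hydride delivery, because the two ring carbons flanking the ketone-bearing centre may not differ enough in size. The fallback sets out from 12 and returns at 13; it corrects the minor epimer by inversion instead of relying on the reduction. The (R)-epimer F8, separated from the reduction mixture, is esterified under Mitsunobu conditions (4-nitrobenzoic acid, PPh3, DIAD, toluene, 0 °C) with inversion to the (S)-4-nitrobenzoate F9, and K2CO3 in MeOH then gives 13.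

Further compounds
F1 | step 5 | (3R,4R)-4-[4-(benzyloxy)-3-methoxybenzoyl]-N-methoxy-N-methyloxolane-3-carboxamide | COc1cc(C(=O)[C@H]2COC[C@@H]2C(=O)N(C)OC)ccc1OCc1ccccc1
F2 | step 5 | (3R,4R)-4-{(S)-[4-(benzyloxy)-3-methoxyphenyl](hydroxy)methyl}-N-methoxy-N-methyloxolane-3-carboxamide | COc1cc([C@@H](O)[C@H]2COC[C@@H]2C(=O)N(C)OC)ccc1OCc1ccccc1
F3 | step 5 | (3R,4R)-4-{(S)-[4-(benzyloxy)-3-methoxyphenyl][(tert-butyldimethylsilyl)oxy]methyl}-N-methoxy-N-methyloxolane-3-carboxamide | COc1cc([C@@H](O[Si](C)(C)C(C)(C)C)[C@H]2COC[C@@H]2C(=O)N(C)OC)ccc1OCc1ccccc1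
F4 | step 5 | (3R,4R)-4-{(S)-[4-(benzyloxy)-3-methoxyphenyl][(tert-butyldimethylsilyl)oxy]methyl}oxolane-3-carbaldehyde | COc1cc([C@@H](O[Si](C)(C)C(C)(C)C)[C@H]2COC[C@@H]2C=O)ccc1OCc1ccccc1
F5 | step 5 | (R)-[4-(benzyloxy)-3-methoxyphenyl][(3R,4R)-4-{(S)-[4-(benzyloxy)-3-methoxyphenyl][(tert-butyldimethylsilyl)oxy]methyl}oxolan-3-yl]methanol | COc1cc([C@@H](O[Si](C)(C)C(C)(C)C)[C@H]2COC[C@@H]2[C@@H](O)c2ccc(OCc3ccccc3)c(OC)c2)ccc1OCc1ccccc1
F6 | step 1 | bis[(1R,2S,5R)-5-methyl-2-(propan-2-yl)cyclohexyl] (1S,2S)-cyclopropane-1,2-dicarboxylate | CC(C)[C@@H]1CC[C@@H](C)C[C@H]1OC(=O)[C@H]1C[C@@H]1C(=O)O[C@@H]1C[C@H](C)CC[C@H]1C(C)C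
F7 | step 1 | (1S,2S)-N1,N2-dimethoxy-N1,N2-dimethylcyclopropane-1,2-dicarboxamide | CON(C)C(=O)[C@H]1C[C@@H]1C(=O)N(C)OC
F8 | step 6 | (R)-[4-(benzyloxy)-3-methoxyphenyl][(3R,4R)-4-{(R)-[4-(benzyloxy)-3-methoxyphenyl][(tert-butyldimethylsilyl)oxy]methyl}oxolan-3-yl]methanol | COc1cc([C@H](O)[C@H]2COC[C@@H]2[C@@H](O[Si](C)(C)C(C)(C)C)c2ccc(OCc3ccccc3)c(OC)c2)ccc1OCc1ccccc1
F9 | step 6 | (S)-[4-(benzyloxy)-3-methoxyphenyl][(3R,4R)-4-{(R)-[4-(benzyloxy)-3-methoxyphenyl][(tert-butyldimethylsilyl)oxy]methyl}oxolan-3-yl]methyl 4-nitrobenzoate | COc1cc([C@@H](OC(=O)c2ccc(cc2)[N+](=O)[O-])[C@H]2COC[C@@H]2[C@@H](O[Si](C)(C)C(C)(C)C)c2ccc(OCc3ccccc3)c(OC)c2)ccc1OCc1ccccc1
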